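If a quick number for the order in coupling partner is wanted for the new flask, two stretches of the earlier runs give it through one concentration, K.

in all of them: starting material 0.082 M; free catalyst 4.1 mM

|  | coupling partner | impurity | remark |
|---|---|---|---|
| violet | 0.123 M | 0.50 mM | run made earlier |
| ochre | 0.123 M | 2 mM | run made earlier |
| amber | 0.061 M | 1 mM | run made earlier |
| flask | 0.123 M | 1.0 mM |  |

- violet (time / h: product / %, starting material / %): 1.50: 18.4, 82.3; 5.00: 53.2, 44.9; 8.00: 75.8, 23.4; 12.0: 92.7, 7.0; 20.0: 97.1, 0; 25.0: 99.8, 0.1
- ochre (time / h: product / %, starting material / %): 2.00: 15.3, 84.2; 3.00: 19.7, 78.9; 5.00: 36.0, 64.9; 8.00: 52.8, 47.9; 15.0: 82.0, 16.4; 25.0: 99.5, 2.0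
- amber (time / h: product / %, starting material / %): 2.00: 12.4, 86.1; 6.00: 37.2, 61.9; 12.0: 57.0, 41.9; 15.0: 64.0, 35.9; 25.0: 72.8, 28.6

(readings scatter by 1 percentage point)

* apparent order in coupling partner when 30% of the starting material are converted (percent change of the rate of making product for one percent more coupling partner charged)

- steps under discussion: coupling partner + free catalyst -> catalyst intermediate A; catalyst intermediate A <-> released group + catalyst intermediate B; starting material + catalyst intermediate B -> catalyst intermediate C; catalyst intermediate C <-> catalyst intermediate D; catalyst intermediate D -> free catalyst + product; free catalyst + impurity -> spent catalyst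

Violet and amber pass through the same starting material in stretches centred on 63.6% and 64.0%, so comparing them there holds it fixed. Let r be the fraction of the charge turned into product per hour over a stretch. Let W be the catalyst charged minus the impurity, taking each impurity to remove one free catalyst. Let C be the coupling partner present mid-stretch, which is its charge less the product made.

violet, 1.50 h to 5.00 h: r = 0.0994 h⁻¹, W = 3.60 mM, C = 0.0936 M

amber, 2.00 h to 12.0 h: r = 0.0446 h⁻¹, W = 3.10 mM, C = 0.0325 M

rate per W, amber over violet: ρ = 0.521

With r proportional to W·C/(K + C), the two stretches give

K = Ca(1 − ρ)/(ρ − Ca/Cv) = 0.0899 M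

This reading is K, the half-saturation constant: the partner level at which the rate per working catalyst reaches 0.5 of its ample-partner value. One percent more charge Q raises the partner present by Q/C percent, so the order in the charge is n = [K/(K + C)]·Q/C. In the new flask at 30% conversion:

C = 0.0984 M, n = 0.597

The forecast says 0.62, on “a partly saturated dependence on coupling partner”, a little above this reckoning.

The new flask gives 0.59 at 2.88 h, so the forecast stands within its margin.

    coupling partner + free catalyst → catalyst intermediate A (k = 0.910 M⁻¹ min⁻¹)
    catalyst intermediate A ⇌ released group + catalyst intermediate B (K = 0.0740 M, k = 0.390 min⁻¹)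
    starting material + catalyst intermediate B → catalyst intermediate C (k = 6.40 M⁻¹ min⁻¹)
    catalyst intermediate C ⇌ catalyst intermediate D (K = 1.20, k = 0.460 min⁻¹)
    catalyst intermediate D → free catalyst + product (k = 0.440 min⁻¹)
    free catalyst + impurity → spent catalyst (k = 2400 M⁻¹ min⁻¹)

The path from free catalyst + impurity to spent catalyst holds the new flask back: with that path taken away, the rate at 30% conversion is 1.32 times the actual one. At 2.00 h spent catalyst in the new flask stands at 24.4% of the catalyst charged, the loss that W subtracts. K compares rates per W, and with 0.105 M of coupling partner present in the new flask at that time, K/(K + C) comes to 46.2%.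

The data are calculated with constants of no real substance, and the scatter is random.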